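(The earlier runs and the new flask are simulated from invented constants, and the scatter is random.)

Hold the peak of complex with two exchanged in millimolar against the incoming ligand charged, and leave percentages aside for a moment.

| setting | ash | birch | oak | flask |
|---|---|---|---|---|
| starting complex | 28 mM | 44 mM | 20 mM | 20 mM |
| incoming ligand | 30 mM | 30 mM | 60 mM | 30.0 mM |
| remark | run made earlier | run made earlier | run made earlier |  |
| time |  |  |  | 6.0 d |

| run | time / d | complex with two exchanged / % | starting complex / % |
|---|---|---|---|
| ash | 0.250 | 5.3 | 12.2 |
| ash | 0.500 | 7.3 | 4.1 |
| ash | 0.833 | 8.7 | 2.1 |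
| ash | 1.67 | 6.9 | 0.9 |
| ash | 2.50 | 6.5 | 0.7 |
| ash | 5.00 | 4.3 | 0.7 |
| birch | 0.250 | 4.3 | 6.9 |
| birch | 0.500 | 6.2 | 4.5 |
| birch | 0.833 | 6.6 | 1.7 |
| birch | 1.67 | 6.7 | 0.2 |
| birch | 2.50 | 3.7 | 0 |
| birch | 5.00 | 4.0 | 0 |
| oak | 0.250 | 14.2 | 9.9 |
| oak | 0.500 | 18.2 | 3.7 |
| oak | 1.04 | 18.5 | 1.3 |
| oak | 2.50 | 13.8 | 0 |
| oak | 5.00 | 9.5 | 0.4 |

(each reading ± 1 percentage point)

- percentages count the starting complex that a species holds: one homo dimer counts as two
- leaving ligand is meant together with its crystals
- solid, in amounts per volume of the solution: crystals
- steps under discussion: starting complex + incoming ligand <-> leaving ligand + complex with one exchanged; complex with one exchanged + incoming ligand <-> leaving ligand + complex with two exchanged; 2 starting complex -> homo dimer; crystals <-> leaving ligand; complex with one exchanged -> side product; complex with two exchanged + incoming ligand <-> leaving ligand + complex with three exchanged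

- time up to 6.0 d at which complex with two exchanged stands highest
- the amount of complex with two exchanged, in percent of the starting complex charged, at that time
- earliest time at which at least nineteen twentieths of that best amount are there, in d
- latest time at which they still are, in d

What can starting complex do? Pair to homo dimer, or exchange with incoming ligand. If each step goes as written, the ratio of the two forward rates at one moment, a selectivity factor, goes as starting complex over incoming ligand, and at fixed incoming ligand it shrinks as starting complex falls.

What do the readings show? From ash to birch, at equal incoming ligand, starting complex rises by a factor 1.57, but the peak read in millimolar rises by 1.21, less than that.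

So what do you carry? Ash gives 0.0812 and oak 0.0617; the flask has oak's starting complex and ash's incoming ligand, so I put it midway, at 0.0714. This w, the peak in millimolar per millimolar of incoming ligand charged, is my rule for 20 mM of starting complex.

Is w constant, then? Not on these readings: oak's is lower than ash's, and ash's peak of 8.7 % carries a scatter of 1 percentage point. It is a rough reading.

Your figure for the flask? 10.7 %, lower than the forecast's.

The forecast says 11.8 % at 0.9 d, with the window from 0.52 d to 1.45 d: “The peak shape follows oak”.

The flask gives 11.2 % at 1.02 d, with the window from 0.652 d to 1.60 d, so it opens later than the forecast said.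

    starting complex + incoming ligand ⇌ leaving ligand + complex with one exchanged (K = 54.0, k = 3.10 L mol⁻¹ h⁻¹)
    complex with one exchanged + incoming ligand ⇌ leaving ligand + complex with two exchanged (K = 1.40, k = 8.40 L mol⁻¹ h⁻¹)
    2 starting complex → homo dimer (k = 17.0 L mol⁻¹ h⁻¹)
    crystals ⇌ leaving ligand, rate k4*(cs4 - [leaving ligand]) while solid is left; crystals form when [leaving ligand] > cs4 (solubility = 12.0 mM, k = 0.970 h⁻¹)
    complex with one exchanged → side product (k = 0.0590 h⁻¹)
    complex with two exchanged + incoming ligand ⇌ leaving ligand + complex with three exchanged (K = 0.130, k = 4.20 L mol⁻¹ h⁻¹)

The flask's w comes to 0.0747. For a neighbour flask with 18 mM of incoming ligand and the same 20 mM of starting complex my w gives 6.43 %, and the peak of that neighbour flask stands at 6.75 %, a w of 0.0750. In the flask itself, pairing ran while starting complex lasted: by 0.600 d homo dimer held 72.0 %, with 4.95 % of starting complex left. Afterwards, with homo dimer steady at 72.9 %, complex with one exchanged went on to side product, which reached 19.3 % at 6.00 d, when complex with two exchanged stood at 4.84 %.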